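**Retrosynthetic overview**

1. Target ⇒ bridged keto ether 21 by O‑demethylation, double Rieche formylation and removal of the C3 carbonyl group.
2. 21 ⇒ tricyclic dienone 15: the oxepine (O–C1) closes last by oxa‑Michael addition after enone transposition; before that C4–CH3 comes from α‑methylation of the extended enolate and C10–H from a 1,6‑hydride addition.
3. 15 ⇒ cyclopentenone 13: the cycloheptane is closed at C1–C10 by an intramolecular vinylogous aldol condensation.
4. 13 ⇒ aldehyde 10 (from (+)‑2‑carene; C6 and C7 bought) + vinyl ketone 6 (C7' set by organocatalysis), joined by Stetter reaction and aldol cyclisation (C5–C1, then C4=C5).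
5. Enabling feature: C1 is the γ‑carbon of the cyclopentenone C3(=O)–C4=C5, and the cis‑fused gem‑dimethylcyclopropane C6–C7–C11 holds the C8–C9–C10(=O) arm syn to it, so the ring C1–C5–C6–C7–C8–C9–C10 can close. Ring order: arene and cyclopropane (bought) → cyclopentenone → cycloheptane → oxepine.

Key step: step 10

Remark: atoms are numbered as in aromadendrane (C1 = O‑bearing ring‑fusion carbon, C2/C3 = ring CH2, C4 = quaternary C–CH3, C5 = ring‑fusion CH, C6/C7 = cyclopropane CH, C8/C9 = CH2, C10 = CH–CH3, C11 = CMe2); C7' is the benzylic carbon; β is the face of the CMe2 bridge (H6, H7 are α).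
Remark: carbinol centres that are oxidised later (C3 of 4 and 5, C10 of 9–12) are carried as epimer mixtures.

**Route**

Step 1
Reactants: 1 3,5‑dimethoxyphenol; 2 (E)‑5‑methylhex‑2‑enal
Product: 3 (4R)‑5,7‑dimethoxy‑4‑(2‑methylpropyl)chroman‑2‑ol
Conditions: (S)‑α,α‑diphenylprolinol trimethylsilyl ether (cat.), PhCO2H (cat.), toluene, rt
Reagents that add atoms: none
Why: Iminium‑catalysed asymmetric Friedel–Crafts alkylation of the phenol through its ortho carbon followed by hemiacetalisation (phenol–enal annulation); the catalyst shields one face of the E‑iminium ion, so the arene adds to the β‑carbon from the open face and sets the benzylic centre (later C7') as R by catalyst control.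

Step 2
Reactants: 3 chromanol
Product: 4 (5R)‑5‑(2‑hydroxy‑4,6‑dimethoxyphenyl)‑7‑methyloct‑1‑en‑3‑ol
Conditions: CH2=CHMgBr (3 equiv), THF, 0 °C to rt; aq. NH4Cl
Reagents that add atoms: vinylmagnesium bromide, C=C[Mg]Br
Why: Grignard addition to a lactol: one equivalent deprotonates the hemiacetal, the ring‑opened phenoxide aldehyde is captured by a second equivalent, and the new carbinol centre needs no control because it is oxidised in step 4.

Step 3
Reactants: 4 phenol diol
Product: 5 (5R)‑5‑[4,6‑dimethoxy‑2‑(prop‑2‑enyloxy)phenyl]‑7‑methyloct‑1‑en‑3‑ol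
Conditions: allyl bromide, K2CO3, acetone, 56 °C
Reagents that add atoms: allyl bromide, C=CCBr
Why: Williamson ether synthesis that is selective for the phenol because carbonate deprotonates only the phenolic OH and not the secondary alcohol.

Step 4
Reactants: 5 allylic alcohol
Product: 6 (5R)‑5‑[4,6‑dimethoxy‑2‑(prop‑2‑enyloxy)phenyl]‑7‑methyloct‑1‑en‑3‑one
Conditions: Dess–Martin periodinane, NaHCO3, CH2Cl2, 0 °C
Reagents that add atoms: none
Why: Dess–Martin oxidation of the allylic alcohol gives the vinyl ketone under buffered conditions that do not epimerise the benzylic centre or add to the new enone.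

Step 5
Reactants: 7 (+)‑2‑carene
Product: 9 4‑[(1R,3S)‑3‑(hydroxymethyl)‑2,2‑dimethylcyclopropyl]butan‑2‑ol, via keto aldehyde 8 (not isolated)
Conditions: O3, CH2Cl2/MeOH, −78 °C; Me2S; then NaBH4, 0 °C
Reagents that add atoms: ozone, [O-][O+]=O
Why: Ozonolysis with reductive work‑up cleaves the only C=C bond and borohydride reduces both carbonyl groups, so the cis‑cyclopropane stereocentres C6 and C7 are taken over unchanged from the chiral pool and the C10 carbinol centre is a mixture that is oxidised in step 9.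

Step 6
Reactants: 9 diol
Product: 10 (1S,3R)‑3‑(3‑hydroxybutyl)‑2,2‑dimethylcyclopropane‑1‑carbaldehyde
Conditions: TEMPO (cat.), PhI(OAc)2, CH2Cl2, rt
Reagents that add atoms: none
Why: TEMPO/oxoammonium oxidation is selective for the primary alcohol over the secondary one, which leaves C10 at the alcohol level so that no ketone enolate can compete when the cyclopentenone is built.

Step 7
Reactants: 10 hydroxy aldehyde; 6 vinyl ketone
Product: 11 (6R)‑6‑[4,6‑dimethoxy‑2‑(prop‑2‑enyloxy)phenyl]‑1‑[(1S,3R)‑3‑(3‑hydroxybutyl)‑2,2‑dimethylcyclopropyl]‑8‑methylnonane‑1,4‑dione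
Conditions: 3‑benzyl‑5‑(2‑hydroxyethyl)‑4‑methylthiazolium chloride (cat.), Et3N, EtOH, 75 °C
Reagents that add atoms: none
Why: Stetter reaction in which the Breslow intermediate of the aldehyde adds as an acyl anion equivalent to the β‑carbon of the vinyl ketone, forming the C5–C1 bond and the 1,4‑diketone without touching a stereocentre.

Step 8
Reactants: 11 1,4‑diketone
Product: 12 cyclopentenone: 2‑(1‑aryl‑3‑methylbutyl)‑3‑[cis‑3‑(3‑hydroxybutyl)‑2,2‑dimethylcyclopropyl]cyclopent‑2‑en‑1‑one (aryl = 4,6‑dimethoxy‑2‑allyloxyphenyl)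
Conditions: KOH, EtOH/H2O, 78 °C
Reagents that add atoms: none
Why: Base‑mediated intramolecular aldol condensation of a 1,4‑diketone, in which attack of C4 on the cyclopropyl ketone C5 is the only mode that gives a five‑membered ring, furnishes the tetrasubstituted cyclopentenone as in jasmone‑type syntheses.

Step 9
Reactants: 12 hydroxy enone
Product: 13 keto enone: as 12 but with a 3‑oxobutyl chain (C10 methyl ketone)
Conditions: Dess–Martin periodinane, NaHCO3, CH2Cl2, 0 °C to rt
Reagents that add atoms: none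
Why: Dess–Martin oxidation of the secondary alcohol unmasks the C10 methyl ketone only after the C5 carbonyl group has been consumed, so the competing aldol of a 1,6‑diketone to a bicyclic five‑membered by‑product can no longer occur.

Step 10
Reactants: 13 keto enone
Product: 15 tricyclic dienone (5‑7‑3 core, C3=O, C4=C5, C1=C10, 6αH, 7αH, side chain on C4), via vinylogous aldol adduct 14 (not isolated)
Conditions: KOH, EtOH, 78 °C
Reagents that add atoms: none
Why: Base removes a γ‑proton (C1–H) of the cyclopentenone to give the extended dienolate O–C3=C4–C5=C1, whose γ‑carbon C1 adds to the C10 methyl ketone, and E1cB loss of water from adduct 14 gives the fully conjugated dienone. The closest known reaction type is the intramolecular vinylogous aldol condensation (cyclodehydration through the γ‑position of a cyclic enone). The seven‑membered carbocycle C1–C5–C6–C7–C8–C9–C10 is closed in the 7‑(enolendo)‑exo‑trig mode onto the ketone carbonyl. No stereocentre is created (C1 and C10 become sp2), and C6, C7 and C7' are not enolisable under the conditions. The step needs γ‑ over α‑ and α'‑selectivity and must outrun reactions of the methyl ketone enolates: attack through C4 gives an aldol that cannot dehydrate and reverts, attack through C2 would need an eight‑membered ring, and only the γ‑adduct can eliminate to the thermodynamic sink. The cis‑cyclopropane holds the cyclopentenone and the C8–C9–C10 chain on the same side, so that C10 lies within reach of C1.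

Step 11
Reactants: 15 dienone
Product: 16 dimethyl(phenyl)silyl dienol ether (C3–OSi, C3=C4, C5=C1, 10αH, 10β‑CH3)
Conditions: [(Ph3P)CuH]6 (cat.), PhMe2SiH, toluene, rt
Reagents that add atoms: dimethylphenylsilane, C[SiH](C)c1ccccc1
Why: Copper hydride conjugate reduction with silane turnover takes the 1,6‑course because the β‑carbon C5 is fully substituted, and the hydride reaches the δ‑carbon C10 from the α‑face, away from the CMe2 bridge of the cyclopropane, which sets C10 by substrate control while the dienolate is trapped on oxygen.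

Step 12
Reactants: 16 silyl dienol ether
Product: 18 β,γ‑enone with quaternary C4 (4α‑CH3, 4β side chain, C5=C1, C3=O), via lithium dienolate 17 (not isolated)
Conditions: MeLi, THF, 0 °C; then MeI, −78 to 0 °C
Reagents that add atoms: iodomethane, CI
Why: Methyllithium cleaves the Si–O bond to give the regiodefined lithium dienolate, which is alkylated at its α‑carbon C4 (deconjugative α‑alkylation of an extended enolate), and methyl iodide enters from the α‑face because the β‑face is covered by the CMe2 group of the cyclopropane next to C5 and by the aryl group in the reactive side‑chain rotamer, which sets C4 by substrate control.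

Step 13
Reactants: 18 β,γ‑enone
Product: 21 bridged keto ether (3‑oxo derivative of the bis‑O‑methyl, formyl‑free target), via phenol 19 (not isolated), via conjugated enone 20 (not isolated)
Conditions: Pd(PPh3)4 (cat.), K2CO3, MeOH, 50 °C
Reagents that add atoms: none
Why: Palladium‑catalysed deallylation through a π‑allyl complex frees the phenoxide, base moves the C5=C1 double bond into conjugation with the ketone on the only side open to it because C4 is quaternary, C5 is reprotonated under thermodynamic control with H5 on the β‑face so that the cyclopropane points away from the aryl‑bearing substituent, and intramolecular oxa‑Michael addition of the phenoxide to the β‑carbon C1 closes the oxepine ring with C1 fixed by the tether.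

Step 14
Reactants: 21 bridged keto ether
Product: 22 tosylhydrazone of 21
Conditions: TsNHNH2, MeOH, 50 °C
Reagents that add atoms: 4‑methylbenzenesulfonohydrazide, Cc1ccc(cc1)S(=O)(=O)NN
Why: Tosylhydrazone formation at the cyclopentanone carbonyl, which is open on its CH2 side, proceeds under near‑neutral conditions that do not enolise the β‑aryloxy ketone.

Step 15
Reactants: 22 tosylhydrazone
Product: 23 bis‑O‑methyl, formyl‑free target (C3 = CH2)
Conditions: catecholborane, CHCl3, 0 °C; then NaOAc·3H2O, 60 °C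
Reagents that add atoms: none
Why: Kabalka reduction of the tosylhydrazone (hydroboration of C=N, then acetate‑induced loss of sulfinate and N2) turns C3 into CH2 without passing through a ketone enolate that could expel the β‑aryloxide.

Step 16
Reactants: 23 aryl ether
Product: 24 bis‑O‑methyl ether of the target (two CHO groups in place)
Conditions: Cl2CHOMe (excess), AgOTf, CH2Cl2, −40 to 0 °C; aq. NaHCO3
Reagents that add atoms: dichloromethyl methyl ether, COC(Cl)Cl; water, O
Why: Rieche formylation under silver activation attacks the only two free ring positions, each flanked by two oxygen substituents, and avoids the strong Lewis acids that could ionise the tertiary aryl ether or open the cyclopropane.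

Step 17
Reactants: 24 dialdehyde bis‑methyl ether
Product: 25 CNP0189833.2 (target)
Conditions: NaSEt, DMF, 100 °C; aq. HCl
Reagents that add atoms: none
Why: Thiolate cleaves the two aryl methyl ethers by SN2 attack at methyl, activated by the ortho and para formyl groups, while the third ether carbon is tertiary and inert to SN2 displacement.

**Compound list**

1 | 3,5‑dimethoxyphenol | COc1cc(O)cc(OC)c1 | starting material
2 | (E)‑5‑methylhex‑2‑enal | CC(C)C/C=C/C=O | starting material
3 | (4R)‑5,7‑dimethoxy‑4‑(2‑methylpropyl)chroman‑2‑ol (anomer mixture) | CC(C)C[C@@H]1CC(O)Oc2cc(OC)cc(OC)c21 | intermediate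
4 | (5R)‑5‑(2‑hydroxy‑4,6‑dimethoxyphenyl)‑7‑methyloct‑1‑en‑3‑ol (C3 epimers) | CC(C)C[C@H](CC(O)C=C)c1c(O)cc(OC)cc1OC | intermediate
5 | (5R)‑5‑[4,6‑dimethoxy‑2‑(prop‑2‑enyloxy)phenyl]‑7‑methyloct‑1‑en‑3‑ol | CC(C)C[C@H](CC(O)C=C)c1c(OCC=C)cc(OC)cc1OC | intermediate
6 | (5R)‑5‑[4,6‑dimethoxy‑2‑(prop‑2‑enyloxy)phenyl]‑7‑methyloct‑1‑en‑3‑one | CC(C)C[C@H](CC(=O)C=C)c1c(OCC=C)cc(OC)cc1OC | intermediate
7 | (+)‑2‑carene, (1S,6R)‑3,7,7‑trimethylbicyclo[4.1.0]hept‑2‑ene | CC1=C[C@H]2[C@@H](CC1)C2(C)C | starting material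
8 | (1S,3R)‑2,2‑dimethyl‑3‑(3‑oxobutyl)cyclopropane‑1‑carbaldehyde (cis) | O=C[C@H]1[C@@H](CCC(C)=O)C1(C)C | intermediate
9 | 4‑[(1R,3S)‑3‑(hydroxymethyl)‑2,2‑dimethylcyclopropyl]butan‑2‑ol (cis; C2 epimers) | OC[C@H]1[C@@H](CCC(C)O)C1(C)C | intermediate
10 | (1S,3R)‑3‑(3‑hydroxybutyl)‑2,2‑dimethylcyclopropane‑1‑carbaldehyde (cis) | O=C[C@H]1[C@@H](CCC(C)O)C1(C)C | intermediate
11 | (6R)‑6‑[4,6‑dimethoxy‑2‑(prop‑2‑enyloxy)phenyl]‑1‑[(1S,3R)‑3‑(3‑hydroxybutyl)‑2,2‑dimethylcyclopropyl]‑8‑methylnonane‑1,4‑dione | CC(C)C[C@H](CC(=O)CCC(=O)[C@H]1[C@@H](CCC(C)O)C1(C)C)c1c(OCC=C)cc(OC)cc1OC | intermediate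
12 | 2‑(1‑aryl‑3‑methylbutyl)‑3‑[cis‑3‑(3‑hydroxybutyl)‑2,2‑dimethylcyclopropyl]cyclopent‑2‑en‑1‑one (aryl = 4,6‑dimethoxy‑2‑allyloxyphenyl; benzylic centre as set in step 1) | CC(C)C[C@H](C1=C(CCC1=O)[C@H]2[C@@H](CCC(C)O)C2(C)C)c1c(OCC=C)cc(OC)cc1OC | intermediate
13 | 2‑(1‑aryl‑3‑methylbutyl)‑3‑[cis‑2,2‑dimethyl‑3‑(3‑oxobutyl)cyclopropyl]cyclopent‑2‑en‑1‑one | CC(C)C[C@H](C1=C(CCC1=O)[C@H]2[C@@H](CCC(C)=O)C2(C)C)c1c(OCC=C)cc(OC)cc1OC | intermediate
14 | vinylogous aldol adduct: tricyclic 10‑hydroxy‑4‑en‑3‑one (C1–H, C10–OH; epimers) | CC(C)C[C@H](C1=C2[C@H]3[C@@H](CCC(C)(O)C2CC1=O)C3(C)C)c1c(OCC=C)cc(OC)cc1OC | intermediate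
15 | tricyclic 1(10),4‑dien‑3‑one with the 1‑aryl‑3‑methylbutyl group on C4 (6αH,7αH) | CC(C)C[C@H](C1=C2[C@H]3[C@@H](CCC(C)=C2CC1=O)C3(C)C)c1c(OCC=C)cc(OC)cc1OC | intermediate
16 | 3‑[dimethyl(phenyl)silyloxy] 3,5(1)‑diene (10αH, 10β‑CH3) | CC(C)C[C@@H](c1c(OCC=C)cc(OC)cc1OC)C1=C(O[Si](C)(C)c2ccccc2)CC2=C1[C@H]1[C@@H](CC[C@@H]2C)C1(C)C | intermediate
17 | lithium dienolate corresponding to 16 | CC(C)C[C@@H](c1c(OCC=C)cc(OC)cc1OC)C1=C(O[Li])CC2=C1[C@H]1[C@@H](CC[C@@H]2C)C1(C)C | intermediate
18 | 4α‑methyl‑4β‑(1‑aryl‑3‑methylbutyl) 1(5)‑en‑3‑one (aryl O‑allyl) | CC(C)C[C@@H](c1c(OCC=C)cc(OC)cc1OC)[C@@]1(C)C(=O)CC2=C1[C@H]1[C@@H](CC[C@@H]2C)C1(C)C | intermediate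
19 | free phenol corresponding to 18 | CC(C)C[C@@H](c1c(O)cc(OC)cc1OC)[C@@]1(C)C(=O)CC2=C1[C@H]1[C@@H](CC[C@@H]2C)C1(C)C | intermediate
20 | conjugated 1‑en‑3‑one (C1=C2, 5βH) with free phenol | CC(C)C[C@@H](c1c(O)cc(OC)cc1OC)[C@@]1(C)C(=O)C=C2[C@@H]1[C@H]1[C@@H](CC[C@@H]2C)C1(C)C | intermediate
21 | bridged keto ether: 3‑oxo derivative of the bis‑O‑methyl, formyl‑free target | CC(C)C[C@H]1c2c(OC)cc(OC)cc2O[C@]23CC(=O)[C@@]1(C)[C@H]2[C@H]1[C@@H](CC[C@@H]3C)C1(C)C | intermediate
22 | tosylhydrazone of 21 | CC(C)C[C@H]1c2c(OC)cc(OC)cc2O[C@]23CC(=NNS(=O)(=O)c4ccc(C)cc4)[C@@]1(C)[C@H]2[C@H]1[C@@H](CC[C@@H]3C)C1(C)C | intermediate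
23 | bis‑O‑methyl, formyl‑free target | CC(C)C[C@H]1c2c(OC)cc(OC)cc2O[C@]23CC[C@@]1(C)[C@H]2[C@H]1[C@@H](CC[C@@H]3C)C1(C)C | intermediate
24 | bis‑O‑methyl ether of the target | CC(C)C[C@H]1c2c(OC)c(C=O)c(OC)c(C=O)c2O[C@]23CC[C@@]1(C)[C@H]2[C@H]1[C@@H](CC[C@@H]3C)C1(C)C | intermediate
25 | CNP0189833.2 (1β‑aryloxy bridge, 4α‑CH3, 5βH, 6αH, 7αH, 10β‑CH3, C7' R) | CC(C)C[C@H]1c2c(O)c(C=O)c(O)c(C=O)c2O[C@]23CC[C@@]1(C)[C@H]2[C@H]1[C@@H](CC[C@@H]3C)C1(C)C | target

**Count and risks**

Total steps: 17. Longest linear sequence: 15 (steps 1–4, then 7–17).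

Steps most likely to fail:

1. Step 13. The ring closure may stall because the equilibrium between the open enone and the strained bridged β‑aryloxy ketone can lie on the side of the enone (retro‑Michael), and long contact with base can epimerise C10 through the γ‑dienolate. Fallback: starting from 18, the deallylation and isomerisation are stopped at the open enone 20, which is isolated. Luche reduction (NaBH4, CeCl3·7H2O, MeOH) should give the allylic alcohol F1. Intramolecular phenoxymercuration (Hg(OCOCF3)2, THF; then NaBH4, aq. NaOH) is irreversible and Markovnikov, and the phenol can only reach the tertiary carbon C1, so it should give the bridged ether alcohol F2. Xanthate formation (NaH, CS2, MeI) gives the xanthate F3, and Barton–McCombie reduction (Bu3SnH, AIBN, toluene, 100 °C) comes back to the route at 23, so steps 14 and 15 are not needed.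

2. Step 12. C‑methylation at the hindered, fully substituted α‑carbon may lose to O‑methylation or to proton transfer and methylation at C2, and the facial preference may erode. Fallback: starting from 16, Furukawa–Simmons–Smith cyclopropanation (Et2Zn, CH2I2, CH2Cl2, 0 °C) of the electron‑rich silyl enol ether double bond C3=C4 from the α‑face should give the siloxycyclopropane F4. Acid‑mediated ring opening (TsOH·H2O, MeOH, 0 °C; Conia methylation) comes back to the route at 18.

3. Step 11. The hydride may be delivered in the 1,4‑ or 1,2‑sense, or without facial control at C10.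

**Further compounds**

F1 | step 13 | allylic alcohol from 20 (C3–OH, C1=C2, free phenol) | CC(C)C[C@@H](c1c(O)cc(OC)cc1OC)[C@@]1(C)C(O)C=C2[C@@H]1[C@H]1[C@@H](CC[C@@H]2C)C1(C)C
F2 | step 13 | bridged ether alcohol (3‑hydroxy analogue of 23) | CC(C)C[C@H]1c2c(OC)cc(OC)cc2O[C@]23CC(O)[C@@]1(C)[C@H]2[C@H]1[C@@H](CC[C@@H]3C)C1(C)C
F3 | step 13 | S‑methyl xanthate of F2 | CC(C)C[C@H]1c2c(OC)cc(OC)cc2O[C@]23CC(OC(=S)SC)[C@@]1(C)[C@H]2[C@H]1[C@@H](CC[C@@H]3C)C1(C)C
F4 | step 12 | siloxycyclopropane from 16 (CH2 across C3–C4 on the α‑face) | CC(C)C[C@@H](c1c(OCC=C)cc(OC)cc1OC)[C@@]12C[C@]1(O[Si](C)(C)c3ccccc3)CC3=C2[C@H]2[C@@H](CC[C@@H]3C)C2(C)C
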